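The C1–C2 bond of ring B is the disconnection on which the route rests. C1 carries the 4-hydroxy-3-methoxyphenyl ring and can therefore be raised to the exocyclic carbon of a para-quinone methide, while C2 is the α-carbon of the aldehyde and turns nucleophilic as an enamine. A single aminocatalytic 1,6-addition thus forms C1–C2, closes ring B, sets both stereocentres and returns the free pendant phenol. Its substrate is ring A bearing, on neighbouring carbons, the quinone methide and an (E)-3-(silyloxymethyl)but-3-enal arm with the aldehyde branch cis to the arene; it is built from 6-bromovanillin by olefination, then aryllithium addition to protected vanillin.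

Key step: step 10

Remarks on the chemistry:
- Locants follow the dihydronaphthalene numbering of the target (C1 aryl-bearing, C2 formyl-bearing, C3 CH2O-bearing, C4 vinylic CH, C4a and C8a ring fusion). Ring A is the benzo ring; ring B is the ring closed in step 10.
- By the CIP rules the acyclic alkene of the cyclisation substrate is E, because CH2OSi outranks CH2CHO. This is the isomer with the aldehyde arm cis to ring A, which step 3 delivers.
- Compounds 3, 10, 12 and 13 are racemates or stereoisomer mixtures, and 14 is a mixture of isomers about its exocyclic double bond. All of these elements disappear or converge before or in step 10.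

Step 1
Reactants: 1 triethyl phosphonoacetate; 2 bromoacetaldehyde dimethyl acetal (2-bromo-1,1-dimethoxyethane)
Product: 3 ethyl 2-(diethoxyphosphoryl)-4,4-dimethoxybutanoate (racemic)
Conditions: NaH, DMF, 0 °C; then 2, Bu4NI (cat.), 80 °C
Reagents that add atoms: none
Why: The sodium enolate of the phosphonoacetate is C-alkylated by the primary bromide in an SN2 reaction, heat and iodide catalysis offsetting the retarding β-alkoxy groups; the new stereocentre becomes sp2 in step 3.

Step 2
Reactants: 4 6-bromovanillin (2-bromo-4-hydroxy-5-methoxybenzaldehyde)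
Product: 5 2-bromo-5-methoxy-4-[(triisopropylsilyl)oxy]benzaldehyde
Conditions: i-Pr3SiCl, imidazole, DMF, rt
Reagents that add atoms: triisopropylsilyl chloride, CC(C)[Si](Cl)(C(C)C)C(C)C
Why: Imidazole-promoted O-silylation of the phenol gives a bulky aryl silyl ether that should tolerate the basic, hydridic, organolithium and acidic steps that follow.

Step 3
Reactants: 5 2-bromo-5-methoxy-4-[(triisopropylsilyl)oxy]benzaldehyde; 3 ethyl 2-(diethoxyphosphoryl)-4,4-dimethoxybutanoate
Product: 6 ethyl (2E)-2-{2-bromo-5-methoxy-4-[(triisopropylsilyl)oxy]benzylidene}-4,4-dimethoxybutanoate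
Conditions: NaH, THF, 0 °C → rt
Reagents that add atoms: none
Why: Horner–Wadsworth–Emmons olefination of an aromatic aldehyde with an α-alkyl phosphonoacetate should favour the E ester (aryl trans to CO2Et, hence cis to the acetal arm), and any Z isomer is removed by chromatography.

Step 4
Reactants: 6 ethyl (2E)-2-{2-bromo-5-methoxy-4-[(triisopropylsilyl)oxy]benzylidene}-4,4-dimethoxybutanoate
Product: 7 (2E)-2-{2-bromo-5-methoxy-4-[(triisopropylsilyl)oxy]benzylidene}-4,4-dimethoxybutan-1-ol
Conditions: i-Bu2AlH, CH2Cl2, −78 °C; aq. potassium sodium tartrate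
Reagents that add atoms: none
Why: 1,2-Reduction of the conjugated ester by the aluminium hydride at low temperature should stop at the allylic alcohol and leave the aryl bromide, acetal, silyl ether and alkene geometry untouched.

Step 5
Reactants: 7 (2E)-2-{2-bromo-5-methoxy-4-[(triisopropylsilyl)oxy]benzylidene}-4,4-dimethoxybutan-1-ol
Product: 8 tert-butyl{[(2E)-2-{2-bromo-5-methoxy-4-[(triisopropylsilyl)oxy]benzylidene}-4,4-dimethoxybutyl]oxy}diphenylsilane
Conditions: t-BuPh2SiCl, imidazole, CH2Cl2, rt
Reagents that add atoms: tert-butyl(chloro)diphenylsilane, CC(C)(C)[Si](Cl)(c1ccccc1)c1ccccc1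
Why: Imidazole-promoted silylation of the primary allylic alcohol installs a tert-butyldiphenylsilyl ether, chosen because it should survive the aqueous acid of step 8 yet fall to fluoride in step 11.

Step 6
Reactants: 9 vanillin
Product: 10 3-methoxy-4-(tetrahydro-2H-pyran-2-yloxy)benzaldehyde (racemic)
Conditions: 3,4-dihydro-2H-pyran, pyridinium p-toluenesulfonate (cat.), CH2Cl2, rt
Reagents that add atoms: 3,4-dihydro-2H-pyran, C1=COCCC1
Why: Acid-catalysed addition of the phenol to the enol ether (tetrahydropyranylation) gives a mixed acetal that is inert to aryllithiums and is cleaved by the same aqueous acid that later opens the dimethyl acetal, so no separate deprotection step is needed.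

Step 7
Reactants: 8 tert-butyl{[(2E)-2-{2-bromo-5-methoxy-4-[(triisopropylsilyl)oxy]benzylidene}-4,4-dimethoxybutyl]oxy}diphenylsilane; 10 3-methoxy-4-(tetrahydro-2H-pyran-2-yloxy)benzaldehyde
Product: 12 {2-[(1E)-2-{[(tert-butyldiphenylsilyl)oxy]methyl}-4,4-dimethoxybut-1-en-1-yl]-4-methoxy-5-[(triisopropylsilyl)oxy]phenyl}[3-methoxy-4-(tetrahydro-2H-pyran-2-yloxy)phenyl]methanol (stereoisomer mixture), via aryllithium 11 (not isolated)
Conditions: n-BuLi, THF, −78 °C; then 10, −78 → −40 °C; aq. NH4Cl
Reagents that add atoms: none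
Why: Bromine–lithium exchange at −78 °C is faster than attack of n-BuLi on the silyl ethers or the acetal, and 1,2-addition of aryllithium 11 to the non-enolisable aldehyde 10 should give the diaryl carbinol, whose stereocentres are erased in steps 8 and 9.

Step 8
Reactants: 12 {2-[(1E)-2-{[(tert-butyldiphenylsilyl)oxy]methyl}-4,4-dimethoxybut-1-en-1-yl]-4-methoxy-5-[(triisopropylsilyl)oxy]phenyl}[3-methoxy-4-(tetrahydro-2H-pyran-2-yloxy)phenyl]methanol
Product: 13 (3E)-3-{[(tert-butyldiphenylsilyl)oxy]methyl}-4-{2-[hydroxy(4-hydroxy-3-methoxyphenyl)methyl]-5-methoxy-4-[(triisopropylsilyl)oxy]phenyl}but-3-enal (racemic)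
Conditions: aq. HCl (1 M), THF, 0 °C → rt
Reagents that add atoms: water, O
Why: Acetal hydrolysis in dilute aqueous acid should cleave both the aryl tetrahydropyranyl ether and the dimethyl acetal, while the aryl triisopropylsilyl and alkyl tert-butyldiphenylsilyl ethers are stable and the excess of water returns any benzylic cation to the carbinol.

Step 9
Reactants: 13 (3E)-3-{[(tert-butyldiphenylsilyl)oxy]methyl}-4-{2-[hydroxy(4-hydroxy-3-methoxyphenyl)methyl]-5-methoxy-4-[(triisopropylsilyl)oxy]phenyl}but-3-enal
Product: 14 (3E)-3-{[(tert-butyldiphenylsilyl)oxy]methyl}-4-{5-methoxy-2-[(3-methoxy-4-oxocyclohexa-2,5-dien-1-ylidene)methyl]-4-[(triisopropylsilyl)oxy]phenyl}but-3-enal (para-quinone methide; filtered CH2Cl2 solution, used at once)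
Conditions: 10-camphorsulfonic acid (cat.), MgSO4, CH2Cl2, 0 °C; then solid NaHCO3, filtration
Reagents that add atoms: none
Why: Acid-catalysed 1,6-dehydration of a para-hydroxybenzhydrol, in which ionisation is assisted by the para-methoxy group of ring A and the para-hydroxyl of the pendant ring, loss of the phenolic proton gives the conjugated δ-aryl quinone methide, the drying agent pulls the equilibrium, and the acid is neutralised and filtered off before the aldehyde can enolise appreciably.

Step 10
Reactants: 14 (3E)-3-{[(tert-butyldiphenylsilyl)oxy]methyl}-4-{5-methoxy-2-[(3-methoxy-4-oxocyclohexa-2,5-dien-1-ylidene)methyl]-4-[(triisopropylsilyl)oxy]phenyl}but-3-enal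
Product: 17 (1S,2R)-3-{[(tert-butyldiphenylsilyl)oxy]methyl}-1-(4-hydroxy-3-methoxyphenyl)-6-methoxy-7-[(triisopropylsilyl)oxy]-1,2-dihydronaphthalene-2-carbaldehyde, via dienamine 15 (not isolated), via iminium phenolate 16 (not isolated)
Conditions: (R)-2-[diphenyl(trimethylsilyloxy)methyl]pyrrolidine (20 mol%), PhCO2H (20 mol%), CH2Cl2, −20 °C
Reagents that add atoms: none
Why: Proposed new method: the amine condenses with the aldehyde of 14 to the E,s-trans dienamine 15 (the conjugated enal tautomer would give the same species), its α-carbon C2 adds to the exocyclic quinone methide carbon C1 to give iminium phenolate 16, and proton transfer plus hydrolysis release 17 and the amine; the closest known reaction type is the amine-catalysed enantioselective intermolecular 1,6-addition of aldehyde enamines to para-quinone methides, extended here to a tethered dienamine and a quinone methide without blocking tert-butyl groups. Ring B closes in a 6-exo-trig mode, since the accepting C1=C bond lies outside the new six-membered ring. C2 is controlled by the catalyst: the diphenyl(silyloxy)methyl group of the R amine shields one face of the dienamine, and by the usual steric model attack on the open face should give 2R. C1 is controlled by the ring-closure topology: allylic strain against C8–H and against the C3 substituent should place the quinoid ring and the enamine unit anti across the forming bond, which gives the trans product and therefore 1S, and trans is also the more stable arrangement at the enolisable C2. The step needs α- and not γ-attack of the dienamine, which the tether secures because bonding from C4 to C1 would form a four-membered ring, and it needs C1 and C2 within reach, which the E geometry of the C3=C4 bond from step 3 secures. Rearomatisation of the pendant ring to the guaiacol provides the driving force and should make the addition effectively irreversible under these weakly acidic conditions.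

Step 11
Reactants: 17 (1S,2R)-3-{[(tert-butyldiphenylsilyl)oxy]methyl}-1-(4-hydroxy-3-methoxyphenyl)-6-methoxy-7-[(triisopropylsilyl)oxy]-1,2-dihydronaphthalene-2-carbaldehyde
Product: 18 (1S,2R)-7-hydroxy-1-(4-hydroxy-3-methoxyphenyl)-3-(hydroxymethyl)-6-methoxy-1,2-dihydronaphthalene-2-carbaldehyde (target)
Conditions: Bu4NF, AcOH (1:1), THF, 0 °C → rt
Reagents that add atoms: none
Why: Fluoride-mediated desilylation of the aryl and the primary alkyl silyl ether, buffered with acetic acid so that neither a phenolate (which could open ring B by retro-1,6-addition) nor an enolate of the α-stereogenic β,γ-unsaturated aldehyde is formed, should leave C1 and C2 untouched.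

Compound list
1 | triethyl phosphonoacetate | CCOC(=O)CP(=O)(OCC)OCC | starting material
2 | bromoacetaldehyde dimethyl acetal | COC(CBr)OC | starting material
3 | ethyl 2-(diethoxyphosphoryl)-4,4-dimethoxybutanoate (racemic) | CCOC(=O)C(CC(OC)OC)P(=O)(OCC)OCC | intermediate
4 | 6-bromovanillin | O=Cc1cc(OC)c(O)cc1Br | starting material
5 | 2-bromo-5-methoxy-4-[(triisopropylsilyl)oxy]benzaldehyde | O=Cc1cc(OC)c(O[Si](C(C)C)(C(C)C)C(C)C)cc1Br | intermediate
6 | ethyl (2E)-2-{2-bromo-5-methoxy-4-[(triisopropylsilyl)oxy]benzylidene}-4,4-dimethoxybutanoate | CCOC(=O)/C(CC(OC)OC)=C/c1cc(OC)c(O[Si](C(C)C)(C(C)C)C(C)C)cc1Br | intermediate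
7 | (2E)-2-{2-bromo-5-methoxy-4-[(triisopropylsilyl)oxy]benzylidene}-4,4-dimethoxybutan-1-ol | OC/C(CC(OC)OC)=C/c1cc(OC)c(O[Si](C(C)C)(C(C)C)C(C)C)cc1Br | intermediate
8 | tert-butyl{[(2E)-2-{2-bromo-5-methoxy-4-[(triisopropylsilyl)oxy]benzylidene}-4,4-dimethoxybutyl]oxy}diphenylsilane | CC(C)(C)[Si](c1ccccc1)(c1ccccc1)OC/C(CC(OC)OC)=C/c1cc(OC)c(O[Si](C(C)C)(C(C)C)C(C)C)cc1Br | intermediate
9 | vanillin | COc1cc(C=O)ccc1O | starting material
10 | 3-methoxy-4-(tetrahydro-2H-pyran-2-yloxy)benzaldehyde (racemic) | COc1cc(C=O)ccc1OC1CCCCO1 | intermediate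
11 | aryllithium from 8 (lithium in place of bromine; E alkene retained) | CC(C)(C)[Si](c1ccccc1)(c1ccccc1)OC/C(CC(OC)OC)=C/c1cc(OC)c(O[Si](C(C)C)(C(C)C)C(C)C)cc1[Li] | intermediate
12 | {2-[(1E)-2-{[(tert-butyldiphenylsilyl)oxy]methyl}-4,4-dimethoxybut-1-en-1-yl]-4-methoxy-5-[(triisopropylsilyl)oxy]phenyl}[3-methoxy-4-(tetrahydro-2H-pyran-2-yloxy)phenyl]methanol (stereoisomer mixture) | CC(C)(C)[Si](c1ccccc1)(c1ccccc1)OC/C(CC(OC)OC)=C/c1cc(OC)c(O[Si](C(C)C)(C(C)C)C(C)C)cc1C(O)c1ccc(OC2CCCCO2)c(OC)c1 | intermediate
13 | (3E)-3-{[(tert-butyldiphenylsilyl)oxy]methyl}-4-{2-[hydroxy(4-hydroxy-3-methoxyphenyl)methyl]-5-methoxy-4-[(triisopropylsilyl)oxy]phenyl}but-3-enal (racemic) | O=CC/C(CO[Si](c1ccccc1)(c1ccccc1)C(C)(C)C)=C\c1cc(OC)c(O[Si](C(C)C)(C(C)C)C(C)C)cc1C(O)c1ccc(O)c(OC)c1 | intermediate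
14 | (3E)-3-{[(tert-butyldiphenylsilyl)oxy]methyl}-4-{5-methoxy-2-[(3-methoxy-4-oxocyclohexa-2,5-dien-1-ylidene)methyl]-4-[(triisopropylsilyl)oxy]phenyl}but-3-enal (para-quinone methide; mixture of isomers about the exocyclic double bond) | O=CC/C(CO[Si](c1ccccc1)(c1ccccc1)C(C)(C)C)=C\c1cc(OC)c(O[Si](C(C)C)(C(C)C)C(C)C)cc1C=C1C=CC(=O)C(OC)=C1 | intermediate
15 | E dienamine of 14 with (R)-2-[diphenyl(trimethylsilyloxy)methyl]pyrrolidine (N–CH=CH–C(CH2OSi)=CH–aryl, aldehyde-derived arm cis to ring A) | C[Si](C)(C)OC(c1ccccc1)(c1ccccc1)[C@H]1CCCN1/C=C/C(CO[Si](c1ccccc1)(c1ccccc1)C(C)(C)C)=C\c1cc(OC)c(O[Si](C(C)C)(C(C)C)C(C)C)cc1C=C1C=CC(=O)C(OC)=C1 | intermediate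
16 | iminium phenolate: ring-closed (1S,2R) adduct still bound to the R amine through C=N+ at the former formyl carbon | COc1cc([C@H]2c3cc(O[Si](C(C)C)(C(C)C)C(C)C)c(OC)cc3C=C(CO[Si](c4ccccc4)(c5ccccc5)C(C)(C)C)[C@@H]2C=[N+]6CCC[C@@H]6C(O[Si](C)(C)C)(c7ccccc7)c8ccccc8)ccc1[O-] | intermediate
17 | (1S,2R)-3-{[(tert-butyldiphenylsilyl)oxy]methyl}-1-(4-hydroxy-3-methoxyphenyl)-6-methoxy-7-[(triisopropylsilyl)oxy]-1,2-dihydronaphthalene-2-carbaldehyde | COc1cc([C@H]2c3cc(O[Si](C(C)C)(C(C)C)C(C)C)c(OC)cc3C=C(CO[Si](c4ccccc4)(c5ccccc5)C(C)(C)C)[C@@H]2C=O)ccc1O | intermediate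
18 | (1S,2R)-7-hydroxy-1-(4-hydroxy-3-methoxyphenyl)-3-(hydroxymethyl)-6-methoxy-1,2-dihydronaphthalene-2-carbaldehyde | COc1cc([C@H]2c3cc(O)c(OC)cc3C=C(CO)[C@@H]2C=O)ccc1O | target

Total step count: 11. Longest linear sequence: 9 steps (4 → 18 through steps 2, 3, 4, 5, 7, 8, 9, 10 and 11).

Steps most likely to fail

1. Step 10 (proposed new method).
- What may go wrong: the dienamine may form slowly or close with poor facial or cis/trans discrimination. The quinone methide may decay by hydration or oligomerisation before it is intercepted. The product may re-enter the dienamine manifold and suffer double-bond migration.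
- Fallback (known chemistry), setting out from 14: Me3SiOTf and i-Pr2NEt in CH2Cl2 at −78 °C convert the aldehyde into the trimethylsilyl dienol ether F1. The same silyl triflate activates the quinone methide carbonyl, and F1 should close through C2 in an intramolecular Mukaiyama-type 1,6-addition to the racemic trans aryl trimethylsilyl ether F2. Dilute aqueous acid on work-up cleaves the aryl O–Si bond and leaves the racemic trans aldehyde, that is 17 together with its (1R,2S) enantiomer F3. Preparative HPLC on a chiral stationary phase separates the two, and the route resumes at 17.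

2. Step 9.
- What may go wrong: the acid may trigger unselective ring closure through the enol, or intermolecular arylation of the benzylic cation. The quinone methide may hydrate or oligomerise during filtration and transfer.
- Fallback, setting out from 13: capture of the benzylic cation by sulfinate (TolSO2Na, aqueous HCO2H, rt) gives the sulfone F4, a storable precursor that can be purified. Shaking its CH2Cl2 solution with aqueous Na2CO3 eliminates sulfinate by base-induced 1,6-elimination and delivers 14 in acid-free solution, where the route resumes.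

3. Step 11.
- What may go wrong: fluoride, even buffered, may enolise the α-stereogenic β,γ-unsaturated aldehyde (epimerisation, double-bond migration), or ionise the phenol and open ring B by retro-1,6-addition. The primary silyl ether may also be slow to leave.
- Fallback, setting out from 17: HC(OMe)3 and pyridinium p-toluenesulfonate in MeOH mask the aldehyde as the dimethyl acetal F5, in which C2–H is no longer activated. Bu4NF in THF then removes both silyl groups to give the triol acetal F6. Dilute aqueous acid (aq. AcOH, THF) hydrolyses the acetal and the route ends at 18.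

Further compounds
F1 | step 10 | trimethylsilyl dienol ether of 14 (enol ether geometry not defined) | C[Si](C)(C)OC=C/C(CO[Si](c1ccccc1)(c1ccccc1)C(C)(C)C)=C\c1cc(OC)c(O[Si](C(C)C)(C(C)C)C(C)C)cc1C=C1C=CC(=O)C(OC)=C1
F2 | step 10 | racemic trans aryl trimethylsilyl ether of the ring-closed aldehyde (one enantiomer drawn) | COc1cc([C@H]2c3cc(O[Si](C(C)C)(C(C)C)C(C)C)c(OC)cc3C=C(CO[Si](c4ccccc4)(c5ccccc5)C(C)(C)C)[C@@H]2C=O)ccc1O[Si](C)(C)C
F3 | step 10 | (1R,2S) enantiomer of 17 | COc1cc([C@@H]2c3cc(O[Si](C(C)C)(C(C)C)C(C)C)c(OC)cc3C=C(CO[Si](c4ccccc4)(c5ccccc5)C(C)(C)C)[C@H]2C=O)ccc1O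
F4 | step 9 | (3E)-3-{[(tert-butyldiphenylsilyl)oxy]methyl}-4-{2-[(4-hydroxy-3-methoxyphenyl)(4-methylphenylsulfonyl)methyl]-5-methoxy-4-[(triisopropylsilyl)oxy]phenyl}but-3-enal (racemic) | O=CC/C(CO[Si](c1ccccc1)(c1ccccc1)C(C)(C)C)=C\c1cc(OC)c(O[Si](C(C)C)(C(C)C)C(C)C)cc1C(c1ccc(O)c(OC)c1)S(=O)(=O)c1ccc(C)cc1
F5 | step 11 | dimethyl acetal of 17, (1S,2R) | COc1cc([C@H]2c3cc(O[Si](C(C)C)(C(C)C)C(C)C)c(OC)cc3C=C(CO[Si](c4ccccc4)(c5ccccc5)C(C)(C)C)[C@@H]2C(OC)OC)ccc1O
F6 | step 11 | dimethyl acetal of 18, (1S,2R) | COc1cc([C@H]2c3cc(O)c(OC)cc3C=C(CO)[C@@H]2C(OC)OC)ccc1O
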